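The earlier runs and the new flask are simulated from invented constants.

Ring at the last reading stands at 70.0% in winter (charge 0.014 M) and at 6.4% in dawn (charge 1.5 M), much less than in winter. A first-order closure by itself gives one percentage at every charge, so a second loss of starting material, of higher order, must compete with it. Second order is the trial here.

| setting | winter | noon | dawn | amber | violet | blue | red | green |
|---|---|---|---|---|---|---|---|---|
| starting material | 0.014 M | 0.21 M | 1.5 M | 0.020 M | 0.060 M | 0.20 M | 0.60 M | 2.0 M |
| remark | run made earlier | run made earlier | run made earlier |  |  |  |  |  |
| time |  |  |  | 2.0 h | 2.0 h | 2.0 h | 2.0 h | 2.0 h |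

- winter (time / min: ring / %): 8.00: 22.4; 20.0: 43.3; 40.0: 62.0; 60.0: 70.0
- noon (time / min: ring / %): 5.00: 10.0; 12.0: 15.3; 25.0: 20.0; 60.0: 23.9
- dawn (time / min: ring / %): 8.00: 3.8; 20.0: 4.8; 40.0: 6.2; 60.0: 6.4

(each reading ± 0.3 percentage points)

- a reading or a percentage of ring counts all its forms, free or not
- "hardly changes" means that all values lie within two and a half points (for a concentration: within two and a half percent of the largest)

- amount of ring at the end, in percent of the starting material charged for amber, violet, blue, red, green, in this order
- how the row runs (rises, then falls / falls all the way / falls, then rises / rises all the way / hardly changes)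

1. Let starting material fall as −k c(starting material) − q c(starting material)^2, with charge C. Two times then compete: the closure time 1/k and the loss time at the start, 1/(qC). Their ratio is a = qC/k.

2. Ring is made at k c(starting material). Integrating gives the ring fraction y = ln(1 + a f)/a, where f = 1 − exp(−kt). As t grows, f tends to one.

3. Noon's last reading, taken with f as one, gives a of about 9.97.

4. Scaling that a to winter's charge and inserting winter's reading at 20.0 min gives k = 0.0348 min⁻¹, a closure time of 28.7 min. So f at 60.0 min was 0.876, not one.

5. Solving noon again with that f gives the crossover concentration c*, at which closure and loss use starting material equally fast: 0.0227 M. Then a = C/c*, and c*/c(starting material) is the selectivity factor.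

6. Dawn played no part in this. The formula gives it 6.17% at 60.0 min, against the reading of 6.4%.

7. The loss time at the start is 32.6 min in amber and 0.326 min in green. With 2.0 h allowed, this reckoning gives 70.9%, 48.5%, 25.8%, 12.5% and 5.08%, a row that falls at each step.

The forecast, differing slightly from this reckoning in its figures, gives 71%, 49%, 26%, 12.7% and 5.2%, a row that falls all the way: “The row falls throughout.”

The flask gives 71.0%, 48.8%, 26.2%, 12.8% and 5.29%, and the row falls all the way.

    2 starting material → open dimer (k = 0.0129 M⁻¹ s⁻¹)
    starting material → ring (k = 5.85 × 10⁻⁴ s⁻¹)
    starting material + ring ⇌ idle adduct, settled at all times (K = 1.80 M⁻¹)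
    crystals ⇌ ring, rate k4*(cs4 - [ring]) while solid is left; crystals form when [ring] > cs4 (solubility = 0.0730 M, k = 0.0126 s⁻¹)

In amber, closure uses starting material 1.1 times as fast as loss to open dimer just after the start, where c*/C gives 1.13, and 130 times as fast at 2.00 h, where 0.847% of the starting material remains and c* gives 134. In red, c*/C is 0.0378 at the start and the end formula gives 12.5%, while the flask holds 12.8% ring at 2.00 h, crystals counted in.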